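**Plan**

- Numbering used below: C1 lactone carbonyl, C2=C3 enoate, C5 piperidine N–CH, C9 spiro carbon, C10–C12 cyclopentane CH2 groups, C13 cyclopentane CH, C14 CH(CH3), C15=C16 cis-alkene, C17 carbinol, C18=C19(Cl), C21 OCH2, C23 NCH2.
- Retrosynthesis: cut O–C1 (macrolactone), then C16–C17 (alkynylation; the cis C15=C16 alkene is a semi-reduced alkyne), then C2=C3 (ring-closing metathesis) and N–C23 (N-alkylation), then N–C5 (SN2 closure of the piperidine), and last N–C9.
- Enabling feature: the spiro carbon C9 is vicinal to the cyclopentane CH (C13), whose side chain can be tied back to nitrogen as a temporary γ-lactam (N–C15(=O)–C14–C13–C9). With C9=C10 as a ring alkene and C11–H as the ene hydrogen, an acylnitroso group on the C13 acetyl arm forms N–C9 by an intramolecular ene reaction that can only give the cis-fused lactam, so N ends up cis to the C14 arm as in the target.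
- Forward, core: 2-alkylcyclopentenone, then CBS reduction (the only catalyst-set stereocentre of the carbocycle), Johnson–Claisen (C13), acylnitroso ene (C9), convex-face methylation of the lactam (C14), Keck allylation and SN2 inversion (C5, piperidine), N-alkylation and metathesis (dehydroquinolizidine), then the C15 alkyne.
- Forward, side chain and ring: the ring of 4-chloro-5,6-dihydropyran-2-one fixes the chloroalkene geometry (C17 and C20 cis). ProPhenol alkynylation sets C17, Lindlar reduction gives the 15Z alkene, and lactonisation of the dihydroxy acid at the primary C21–OH closes the 15-membered ring.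

Key step: step 5

Assumption: the ligand hands given for the CBS, Keck and ProPhenol steps follow the usual facial models for these catalyst families; where a model proves reversed on these substrates the antipodal ligand is used.
Assumption: compounds 1, 2, 20 and 25 are taken as purchasable.

**Route**

Step 1
Reactants: 1 4,4-diethoxybut-1-ene; 2 2-bromocyclopent-2-en-1-one
Product: 4 2-(4,4-diethoxybutyl)cyclopent-2-en-1-one, via alkylborane 3 (not isolated)
Conditions: 1, 9-BBN-H, THF, 0 °C to rt; then 2, PdCl2(dppf) (5 mol%), Ph3As, Cs2CO3, DMF/H2O, rt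
Reagents that add atoms: none
Why: Anti-Markovnikov hydroboration of the terminal alkene followed by B-alkyl Suzuki–Miyaura coupling with the α-bromoenone should attach the C5–C8 chain, with C5 masked as an acetal, to the future spiro carbon.

Step 2
Reactants: 4 2-(4,4-diethoxybutyl)cyclopent-2-en-1-one
Product: 5 (1R)-2-(4,4-diethoxybutyl)cyclopent-2-en-1-ol
Conditions: (S)-2-methyl-CBS-oxazaborolidine (20 mol%), BH3·SMe2, THF, −30 °C; MeOH quench
Reagents that add atoms: none
Why: Corey–Bakshi–Shibata reduction in which the α-substituted alkenyl arm acts as the large group should deliver hydride to one face and give the (R)-allylic alcohol.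

Step 3
Reactants: 5 (1R)-2-(4,4-diethoxybutyl)cyclopent-2-en-1-ol
Product: 7 ethyl 2-[(1R)-2-(4,4-diethoxybutyl)cyclopent-2-en-1-yl]acetate, via mixed ketene acetal 6 (not isolated)
Conditions: MeC(OEt)3 (excess), EtCO2H (10 mol%), 140 °C, EtOH distilled off
Reagents that add atoms: triethyl orthoacetate, CC(OCC)(OCC)OCC
Why: Johnson–Claisen rearrangement is suprafacial within the ring, so the carbinol configuration should be transferred to C13 while the alkene moves to C9=C10.

Step 4
Reactants: 7 ethyl 2-[(1R)-2-(4,4-diethoxybutyl)cyclopent-2-en-1-yl]acetate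
Product: 8 2-[(1R)-2-(4,4-diethoxybutyl)cyclopent-2-en-1-yl]-N-hydroxyacetamide
Conditions: NH2OH·HCl, KOH, MeOH, 0 °C to rt
Reagents that add atoms: hydroxylamine hydrochloride, NO.Cl
Why: Base-mediated aminolysis of an unhindered ester by hydroxylamine is the standard hydroxamic acid synthesis and leaves acetal and alkene untouched.

Step 5
Reactants: 8 2-[(1R)-2-(4,4-diethoxybutyl)cyclopent-2-en-1-yl]-N-hydroxyacetamide
Product: 10 (3aR,6aS)-6a-(4,4-diethoxybutyl)-1-hydroxy-3,3a,4,6a-tetrahydrocyclopenta[b]pyrrol-2(1H)-one, via acylnitroso compound 9 (not isolated)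
Conditions: Pr4NIO4, CH2Cl2 (dilute), 0 °C to rt
Reagents that add atoms: none
Why: Periodate should oxidise the hydroxamic acid to the transient acylnitroso compound 9, whose electrophilic nitrogen bonds to C9 while its oxygen takes the allylic hydrogen from C11 on the same face, moving the alkene to C10=C11 and leaving the N-hydroxy lactam. This is an intramolecular acylnitroso ene reaction; the closest known cases are ene cyclisations of cycloalkenylacetyl nitroso compounds to bicyclic N-hydroxy lactams and the ene spirocyclisation that creates fully substituted N-bearing carbons. The five-membered lactam ring (N, C15, C14, C13, C9) closes in the exo sense (5-exo-trig) onto the alkene carbon nearer the tether, with C10 left outside the new ring. The new stereocentre C9 is controlled by C13: the two-atom tether can reach C9 only on the face that carries it, so only the cis-fused bicyclo[3.3.0] product is attainable, with N cis to the C14 arm and the C8 chain trans. The step needs regioselectivity (N to C9 rather than to the less substituted C10 with hydrogen loss from C8, which would give a bridged six-membered lactam) and chemoselectivity against bimolecular decay of 9. The short tether, the strain of the bridged alternative and slow generation of 9 at high dilution should secure both.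

Step 6
Reactants: 10 (3aR,6aS)-6a-(4,4-diethoxybutyl)-1-hydroxy-3,3a,4,6a-tetrahydrocyclopenta[b]pyrrol-2(1H)-one
Product: 11 (3aR,6aS)-6a-(4,4-diethoxybutyl)hexahydrocyclopenta[b]pyrrol-2(1H)-one
Conditions: H2 (4 atm), Raney Ni, EtOH, 50 °C
Reagents that add atoms: none
Why: Catalytic hydrogenation should saturate the cis-disubstituted cyclopentene, and Raney Ni hydrogenolysis of the hydroxamic N–O bond in the same operation should leave the N–H lactam, with no stereocentre involved.

Step 7
Reactants: 11 (3aR,6aS)-6a-(4,4-diethoxybutyl)hexahydrocyclopenta[b]pyrrol-2(1H)-one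
Product: 12 tert-butyl (3aR,6aS)-6a-(4,4-diethoxybutyl)-2-oxohexahydrocyclopenta[b]pyrrole-1(2H)-carboxylate
Conditions: Boc2O, DMAP, Et3N, MeCN, rt to 50 °C
Reagents that add atoms: di-tert-butyl dicarbonate, CC(C)(C)OC(=O)OC(=O)OC(C)(C)C
Why: DMAP-catalysed N-acylation of the lactam gives the N-Boc imide, which is needed both for clean enolate alkylation and for the later reductive ring opening.

Step 8
Reactants: 12 tert-butyl (3aR,6aS)-6a-(4,4-diethoxybutyl)-2-oxohexahydrocyclopenta[b]pyrrole-1(2H)-carboxylate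
Product: 13 tert-butyl (3R,3aR,6aS)-6a-(4,4-diethoxybutyl)-3-methyl-2-oxohexahydrocyclopenta[b]pyrrole-1(2H)-carboxylate
Conditions: LiN(SiMe3)2, THF, −78 °C; MeI, −78 to −40 °C
Reagents that add atoms: iodomethane, CI
Why: Enolate alkylation of the cis-fused bicyclic lactam should occur from the convex face, anti to the cyclopentane ring, which places the C14 methyl group as required (3R).

Step 9
Reactants: 13 tert-butyl (3R,3aR,6aS)-6a-(4,4-diethoxybutyl)-3-methyl-2-oxohexahydrocyclopenta[b]pyrrole-1(2H)-carboxylate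
Product: 14 tert-butyl (3R,3aR,6aS)-3-methyl-2-oxo-6a-(4-oxobutyl)hexahydrocyclopenta[b]pyrrole-1(2H)-carboxylate
Conditions: PPTS (cat.), acetone/H2O, 50 °C
Reagents that add atoms: water, O
Why: Mild acid-catalysed hydrolysis of the acyclic diethyl acetal should unmask the C5 aldehyde without cleaving the Boc imide.

Step 10
Reactants: 14 tert-butyl (3R,3aR,6aS)-3-methyl-2-oxo-6a-(4-oxobutyl)hexahydrocyclopenta[b]pyrrole-1(2H)-carboxylate
Product: 15 tert-butyl (3R,3aR,6aS)-6a-[(4S)-4-hydroxyhept-6-en-1-yl]-3-methyl-2-oxohexahydrocyclopenta[b]pyrrole-1(2H)-carboxylate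
Conditions: allylSnBu3, (R)-BINOL (20 mol%), Ti(OiPr)4 (10 mol%), 4 Å molecular sieves, CH2Cl2, −20 °C; aq. NaHCO3
Reagents that add atoms: allyltributylstannane, C=CC[Sn](CCCC)(CCCC)CCCC
Why: Keck asymmetric allylation should transfer the allyl group to the Re face of the unbranched aldehyde under control of the BINOL–titanium catalyst, giving the (S)-carbinol independently of the remote core stereocentres.

Step 11
Reactants: 15 tert-butyl (3R,3aR,6aS)-6a-[(4S)-4-hydroxyhept-6-en-1-yl]-3-methyl-2-oxohexahydrocyclopenta[b]pyrrole-1(2H)-carboxylate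
Product: 16 tert-butyl (3R,3aR,6aS)-6a-[(4S)-4-(methanesulfonyloxy)hept-6-en-1-yl]-3-methyl-2-oxohexahydrocyclopenta[b]pyrrole-1(2H)-carboxylate
Conditions: MsCl, Et3N, CH2Cl2, 0 °C
Reagents that add atoms: methanesulfonyl chloride, CS(=O)(=O)Cl
Why: Sulfonylation of the secondary alcohol proceeds with retention at C5 and installs the leaving group for the later inversion.

Step 12
Reactants: 16 tert-butyl (3R,3aR,6aS)-6a-[(4S)-4-(methanesulfonyloxy)hept-6-en-1-yl]-3-methyl-2-oxohexahydrocyclopenta[b]pyrrole-1(2H)-carboxylate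
Product: 17 tert-butyl N-[(1S,2R)-2-[(2R)-1-hydroxypropan-2-yl]-1-[(4S)-4-(methanesulfonyloxy)hept-6-en-1-yl]cyclopentyl]carbamate
Conditions: LiBH4, THF, 0 °C to rt
Reagents that add atoms: none
Why: Borohydride reduction of an N-Boc lactam attacks the ring carbonyl and opens the temporary ring to the carbamate and the primary C15 alcohol, while a secondary mesylate should be inert to LiBH4 at this temperature.

Step 13
Reactants: 17 tert-butyl N-[(1S,2R)-2-[(2R)-1-hydroxypropan-2-yl]-1-[(4S)-4-(methanesulfonyloxy)hept-6-en-1-yl]cyclopentyl]carbamate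
Product: 19 (2R)-2-[(1R,5S,7R)-7-(prop-2-en-1-yl)-6-azaspiro[4.5]decan-1-yl]propan-1-ol, via amino mesylate 18 (not isolated)
Conditions: CF3CO2H, CH2Cl2, 0 °C; concentrate; K2CO3, MeCN, 60 °C
Reagents that add atoms: none
Why: Acidolysis of the carbamate frees the amine on C9, which should displace the mesylate in a 6-exo-tet SN2 reaction with inversion at C5 to give the 7R piperidine, the primary alcohol being no competitor.

Step 14
Reactants: 19 (2R)-2-[(1R,5S,7R)-7-(prop-2-en-1-yl)-6-azaspiro[4.5]decan-1-yl]propan-1-ol; 20 methyl 2-(bromomethyl)prop-2-enoate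
Product: 21 methyl 2-{[(1R,5S,7R)-1-[(2R)-1-hydroxypropan-2-yl]-7-(prop-2-en-1-yl)-6-azaspiro[4.5]decan-6-yl]methyl}prop-2-enoate
Conditions: K2CO3, MeCN, 50 °C
Reagents that add atoms: none
Why: N-Alkylation of the hindered secondary amine by this highly reactive allylic bromide (direct or SN2' displacement gives the same product) should be selective over O-alkylation under carbonate.

Step 15
Reactants: 21 methyl 2-{[(1R,5S,7R)-1-[(2R)-1-hydroxypropan-2-yl]-7-(prop-2-en-1-yl)-6-azaspiro[4.5]decan-6-yl]methyl}prop-2-enoate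
Product: 22 methyl (1S,2R,9a'R)-2-[(2R)-1-hydroxypropan-2-yl]-1',4',7',8',9',9a'-hexahydrospiro[cyclopentane-1,6'-quinolizine]-3'-carboxylate
Conditions: TsOH·H2O (1.05 equiv), second-generation Grubbs catalyst (10 mol%), CH2Cl2, 40 °C; aq. NaHCO3
Reagents that add atoms: none
Why: Ring-closing metathesis of the ammonium salt (protonation keeps the amine off ruthenium) should form the six-membered trisubstituted enoate C2=C3 with loss of ethene.

Step 16
Reactants: 22 methyl (1S,2R,9a'R)-2-[(2R)-1-hydroxypropan-2-yl]-1',4',7',8',9',9a'-hexahydrospiro[cyclopentane-1,6'-quinolizine]-3'-carboxylate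
Product: 23 methyl (1S,2R,9a'R)-2-[(2R)-1-oxopropan-2-yl]-1',4',7',8',9',9a'-hexahydrospiro[cyclopentane-1,6'-quinolizine]-3'-carboxylate
Conditions: (COCl)2, DMSO, CH2Cl2, −78 °C; Et3N, −78 to −30 °C
Reagents that add atoms: none
Why: Swern oxidation tolerates the tertiary amine and enoate, and the low temperature should limit epimerisation at C14.

Step 17
Reactants: 23 methyl (1S,2R,9a'R)-2-[(2R)-1-oxopropan-2-yl]-1',4',7',8',9',9a'-hexahydrospiro[cyclopentane-1,6'-quinolizine]-3'-carboxylate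
Product: 24 methyl (1S,2R,9a'R)-2-[(2R)-but-3-yn-2-yl]-1',4',7',8',9',9a'-hexahydrospiro[cyclopentane-1,6'-quinolizine]-3'-carboxylate
Conditions: dimethyl (1-diazo-2-oxopropyl)phosphonate, K2CO3, MeOH, 0 °C to rt
Reagents that add atoms: dimethyl (1-diazo-2-oxopropyl)phosphonate, COP(=O)(OC)C(=[N+]=[N-])C(C)=O
Why: Ohira–Bestmann (Seyferth–Gilbert) homologation should convert the aldehyde to the terminal alkyne under mild base, in which methanolysis of the methyl ester is degenerate.

Step 18
Reactants: 25 dihydro-2H-pyran-2,4(3H)-dione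
Product: 26 4-chloro-5,6-dihydro-2H-pyran-2-one
Conditions: (COCl)2, DMF (cat.), CH2Cl2, 0 °C to rt
Reagents that add atoms: oxalyl chloride, O=C(Cl)C(=O)Cl
Why: Vilsmeier-type activation of the enolised cyclic β-keto lactone gives the vinylogous acid chloride, as with cyclic 1,3-diones.

Step 19
Reactants: 26 4-chloro-5,6-dihydro-2H-pyran-2-one
Product: 27 (2E)-3-chloro-5-hydroxy-N-methoxy-N-methylpent-2-enamide
Conditions: MeNH(OMe)·HCl, i-PrMgCl, THF, −20 to 0 °C; aq. NH4Cl
Reagents that add atoms: N,O-dimethylhydroxylamine hydrochloride, CNOC.Cl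
Why: Aminolysis of the lactone by the magnesium amide (Weinreb amide formation) opens the ring while keeping the ring-enforced alkene geometry, carbonyl cis to the CH2CH2O arm.

Step 20
Reactants: 27 (2E)-3-chloro-5-hydroxy-N-methoxy-N-methylpent-2-enamide
Product: 28 (2E)-5-[(tert-butyldimethylsilyl)oxy]-3-chloro-N-methoxy-N-methylpent-2-enamide
Conditions: TBSCl, imidazole, CH2Cl2, 0 °C to rt
Reagents that add atoms: tert-butyldimethylsilyl chloride, CC(C)(C)[Si](C)(C)Cl
Why: Silylation of the primary alcohol is routine and blocks relactonisation.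

Step 21
Reactants: 28 (2E)-5-[(tert-butyldimethylsilyl)oxy]-3-chloro-N-methoxy-N-methylpent-2-enamide
Product: 29 (2E)-5-[(tert-butyldimethylsilyl)oxy]-3-chloropent-2-enal
Conditions: i-Bu2AlH, THF, −78 °C; Rochelle salt work-up
Reagents that add atoms: none
Why: Hydride reduction of a Weinreb amide stops at the chelated tetrahedral stage and should release the enal on work-up with the alkene geometry intact.

Step 22
Reactants: 24 methyl (1S,2R,9a'R)-2-[(2R)-but-3-yn-2-yl]-1',4',7',8',9',9a'-hexahydrospiro[cyclopentane-1,6'-quinolizine]-3'-carboxylate; 29 (2E)-5-[(tert-butyldimethylsilyl)oxy]-3-chloropent-2-enal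
Product: 30 methyl (1S,2R,9a'R)-2-[(2R,5S,6E)-9-[(tert-butyldimethylsilyl)oxy]-7-chloro-5-hydroxynon-6-en-3-yn-2-yl]-1',4',7',8',9',9a'-hexahydrospiro[cyclopentane-1,6'-quinolizine]-3'-carboxylate
Conditions: Me2Zn (3 equiv), (R,R)-ProPhenol (20 mol%), Ph3P=O (40 mol%), 29 (2 equiv), toluene, 0 °C; aq. NH4Cl
Reagents that add atoms: none
Why: Trost's dinuclear zinc–ProPhenol alkynylation, which accepts α,β-unsaturated aldehydes, should add the zinc acetylide of 24 to the Re face of the enal and set C17 by catalyst control (5S here, the same spatial arrangement as 17R of the target).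

Step 23
Reactants: 30 methyl (1S,2R,9a'R)-2-[(2R,5S,6E)-9-[(tert-butyldimethylsilyl)oxy]-7-chloro-5-hydroxynon-6-en-3-yn-2-yl]-1',4',7',8',9',9a'-hexahydrospiro[cyclopentane-1,6'-quinolizine]-3'-carboxylate
Product: 31 methyl (1S,2R,9a'R)-2-[(2S,3Z,5R,6E)-9-[(tert-butyldimethylsilyl)oxy]-7-chloro-5-hydroxynona-3,6-dien-2-yl]-1',4',7',8',9',9a'-hexahydrospiro[cyclopentane-1,6'-quinolizine]-3'-carboxylate
Conditions: H2 (1 atm), Pd/CaCO3 poisoned with Pb(OAc)2 (Lindlar catalyst), quinoline, EtOAc, rt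
Reagents that add atoms: none
Why: Lindlar semihydrogenation adds H2 syn to the alkyne to give the Z-alkene, and the poisoned catalyst should spare the vinyl chloride and the trisubstituted enoate.

Step 24
Reactants: 31 methyl (1S,2R,9a'R)-2-[(2S,3Z,5R,6E)-9-[(tert-butyldimethylsilyl)oxy]-7-chloro-5-hydroxynona-3,6-dien-2-yl]-1',4',7',8',9',9a'-hexahydrospiro[cyclopentane-1,6'-quinolizine]-3'-carboxylate
Product: 32 methyl (1S,2R,9a'R)-2-[(2S,3Z,5R,6E)-7-chloro-5,9-dihydroxynona-3,6-dien-2-yl]-1',4',7',8',9',9a'-hexahydrospiro[cyclopentane-1,6'-quinolizine]-3'-carboxylate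
Conditions: Bu4NF, THF, 0 °C
Reagents that add atoms: none
Why: Fluoride cleaves the primary silyl ether under conditions that avoid acid, to which the bis-allylic C17 alcohol is sensitive.

Step 25
Reactants: 32 methyl (1S,2R,9a'R)-2-[(2S,3Z,5R,6E)-7-chloro-5,9-dihydroxynona-3,6-dien-2-yl]-1',4',7',8',9',9a'-hexahydrospiro[cyclopentane-1,6'-quinolizine]-3'-carboxylate
Product: 33 (1S,2R,9a'R)-2-[(2S,3Z,5R,6E)-7-chloro-5,9-dihydroxynona-3,6-dien-2-yl]-1',4',7',8',9',9a'-hexahydrospiro[cyclopentane-1,6'-quinolizine]-3'-carboxylic acid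
Conditions: LiOH·H2O, THF/MeOH/H2O, rt; then AcOH to pH 6
Reagents that add atoms: lithium hydroxide, [Li+].[OH-]
Why: Saponification of the conjugated methyl ester is routine and should not disturb the vinyl chloride or the allylic alcohol.

Step 26
Reactants: 33 (1S,2R,9a'R)-2-[(2S,3Z,5R,6E)-7-chloro-5,9-dihydroxynona-3,6-dien-2-yl]-1',4',7',8',9',9a'-hexahydrospiro[cyclopentane-1,6'-quinolizine]-3'-carboxylic acid
Product: 34 target macrolactone CNP0129639.4 (5R,9S,13R,14S,17R; 15Z; 18E in the numbering of the plan)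
Conditions: 2-methyl-6-nitrobenzoic anhydride (MNBA), DMAP, Et3N, CH2Cl2 (1 mM), rt, slow addition of 33
Reagents that add atoms: none
Why: Shiina macrolactonisation through the mixed anhydride should acylate the primary C21–OH, because closure at the secondary C17–OH would need a strained 11-membered ring holding a cis-alkene, while the two cis-alkenes pre-fold the chain for the 15-membered ring.

**Compound list**

1 | 4,4-diethoxybut-1-ene | C=CCC(OCC)OCC | starting material
2 | 2-bromocyclopent-2-en-1-one | O=C1CCC=C1Br | starting material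
3 | 9-(4,4-diethoxybutyl)-9-borabicyclo[3.3.1]nonane | CCOC(OCC)CCCB1C2CCCC1CCC2 | intermediate
4 | 2-(4,4-diethoxybutyl)cyclopent-2-en-1-one | O=C1CCC=C1CCCC(OCC)OCC | intermediate
5 | (1R)-2-(4,4-diethoxybutyl)cyclopent-2-en-1-ol | O[C@@H]1CCC=C1CCCC(OCC)OCC | intermediate
6 | (1R)-2-(4,4-diethoxybutyl)-1-[(1-ethoxyethenyl)oxy]cyclopent-2-ene (mixed ketene acetal) | C=C(OCC)O[C@@H]1CCC=C1CCCC(OCC)OCC | intermediate
7 | ethyl 2-[(1R)-2-(4,4-diethoxybutyl)cyclopent-2-en-1-yl]acetate | CCOC(=O)C[C@@H]1C(CCCC(OCC)OCC)=CCC1 | intermediate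
8 | 2-[(1R)-2-(4,4-diethoxybutyl)cyclopent-2-en-1-yl]-N-hydroxyacetamide | ONC(=O)C[C@@H]1C(CCCC(OCC)OCC)=CCC1 | intermediate
9 | 2-[(1R)-2-(4,4-diethoxybutyl)cyclopent-2-en-1-yl]-1-nitrosoethan-1-one (acylnitroso compound) | O=NC(=O)C[C@@H]1C(CCCC(OCC)OCC)=CCC1 | intermediate
10 | (3aR,6aS)-6a-(4,4-diethoxybutyl)-1-hydroxy-3,3a,4,6a-tetrahydrocyclopenta[b]pyrrol-2(1H)-one | O=C1C[C@H]2CC=C[C@@]2(CCCC(OCC)OCC)N1O | intermediate
11 | (3aR,6aS)-6a-(4,4-diethoxybutyl)hexahydrocyclopenta[b]pyrrol-2(1H)-one | O=C1C[C@H]2CCC[C@@]2(CCCC(OCC)OCC)N1 | intermediate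
12 | tert-butyl (3aR,6aS)-6a-(4,4-diethoxybutyl)-2-oxohexahydrocyclopenta[b]pyrrole-1(2H)-carboxylate | O=C1C[C@H]2CCC[C@@]2(CCCC(OCC)OCC)N1C(=O)OC(C)(C)C | intermediate
13 | tert-butyl (3R,3aR,6aS)-6a-(4,4-diethoxybutyl)-3-methyl-2-oxohexahydrocyclopenta[b]pyrrole-1(2H)-carboxylate | O=C1[C@H](C)[C@H]2CCC[C@@]2(CCCC(OCC)OCC)N1C(=O)OC(C)(C)C | intermediate
14 | tert-butyl (3R,3aR,6aS)-3-methyl-2-oxo-6a-(4-oxobutyl)hexahydrocyclopenta[b]pyrrole-1(2H)-carboxylate | O=C1[C@H](C)[C@H]2CCC[C@@]2(CCCC=O)N1C(=O)OC(C)(C)C | intermediate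
15 | tert-butyl (3R,3aR,6aS)-6a-[(4S)-4-hydroxyhept-6-en-1-yl]-3-methyl-2-oxohexahydrocyclopenta[b]pyrrole-1(2H)-carboxylate | O=C1[C@H](C)[C@H]2CCC[C@@]2(CCC[C@H](O)CC=C)N1C(=O)OC(C)(C)C | intermediate
16 | tert-butyl (3R,3aR,6aS)-6a-[(4S)-4-(methanesulfonyloxy)hept-6-en-1-yl]-3-methyl-2-oxohexahydrocyclopenta[b]pyrrole-1(2H)-carboxylate | O=C1[C@H](C)[C@H]2CCC[C@@]2(CCC[C@H](OS(C)(=O)=O)CC=C)N1C(=O)OC(C)(C)C | intermediate
17 | tert-butyl N-[(1S,2R)-2-[(2R)-1-hydroxypropan-2-yl]-1-[(4S)-4-(methanesulfonyloxy)hept-6-en-1-yl]cyclopentyl]carbamate | OC[C@H](C)[C@H]1CCC[C@@]1(CCC[C@H](OS(C)(=O)=O)CC=C)NC(=O)OC(C)(C)C | intermediate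
18 | (4S)-1-[(1S,2R)-1-amino-2-[(2R)-1-hydroxypropan-2-yl]cyclopentyl]hept-6-en-4-yl methanesulfonate | OC[C@H](C)[C@H]1CCC[C@@]1(CCC[C@H](OS(C)(=O)=O)CC=C)N | intermediate
19 | (2R)-2-[(1R,5S,7R)-7-(prop-2-en-1-yl)-6-azaspiro[4.5]decan-1-yl]propan-1-ol | OC[C@H](C)[C@H]1CCC[C@]12CCC[C@H](CC=C)N2 | intermediate
20 | methyl 2-(bromomethyl)prop-2-enoate | C=C(CBr)C(=O)OC | starting material
21 | methyl 2-{[(1R,5S,7R)-1-[(2R)-1-hydroxypropan-2-yl]-7-(prop-2-en-1-yl)-6-azaspiro[4.5]decan-6-yl]methyl}prop-2-enoate | OC[C@H](C)[C@H]1CCC[C@]12CCC[C@H](CC=C)N2CC(=C)C(=O)OC | intermediate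
22 | methyl (1S,2R,9a'R)-2-[(2R)-1-hydroxypropan-2-yl]-1',4',7',8',9',9a'-hexahydrospiro[cyclopentane-1,6'-quinolizine]-3'-carboxylate | OC[C@H](C)[C@H]1CCC[C@]12CCC[C@@H]3CC=C(C(=O)OC)CN23 | intermediate
23 | methyl (1S,2R,9a'R)-2-[(2R)-1-oxopropan-2-yl]-1',4',7',8',9',9a'-hexahydrospiro[cyclopentane-1,6'-quinolizine]-3'-carboxylate | O=C[C@H](C)[C@H]1CCC[C@]12CCC[C@@H]3CC=C(C(=O)OC)CN23 | intermediate
24 | methyl (1S,2R,9a'R)-2-[(2R)-but-3-yn-2-yl]-1',4',7',8',9',9a'-hexahydrospiro[cyclopentane-1,6'-quinolizine]-3'-carboxylate | C#C[C@H](C)[C@H]1CCC[C@]12CCC[C@@H]3CC=C(C(=O)OC)CN23 | intermediate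
25 | dihydro-2H-pyran-2,4(3H)-dione | O=C1CC(=O)CCO1 | starting material
26 | 4-chloro-5,6-dihydro-2H-pyran-2-one | O=C1C=C(Cl)CCO1 | intermediate
27 | (2E)-3-chloro-5-hydroxy-N-methoxy-N-methylpent-2-enamide | CON(C)C(=O)/C=C(/Cl)CCO | intermediate
28 | (2E)-5-[(tert-butyldimethylsilyl)oxy]-3-chloro-N-methoxy-N-methylpent-2-enamide | CON(C)C(=O)/C=C(/Cl)CCO[Si](C)(C)C(C)(C)C | intermediate
29 | (2E)-5-[(tert-butyldimethylsilyl)oxy]-3-chloropent-2-enal | O=C/C=C(/Cl)CCO[Si](C)(C)C(C)(C)C | intermediate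
30 | methyl (1S,2R,9a'R)-2-[(2R,5S,6E)-9-[(tert-butyldimethylsilyl)oxy]-7-chloro-5-hydroxynon-6-en-3-yn-2-yl]-1',4',7',8',9',9a'-hexahydrospiro[cyclopentane-1,6'-quinolizine]-3'-carboxylate | C[C@@H](C#C[C@@H](O)/C=C(/Cl)CCO[Si](C)(C)C(C)(C)C)[C@H]1CCC[C@]12CCC[C@@H]3CC=C(C(=O)OC)CN23 | intermediate
31 | methyl (1S,2R,9a'R)-2-[(2S,3Z,5R,6E)-9-[(tert-butyldimethylsilyl)oxy]-7-chloro-5-hydroxynona-3,6-dien-2-yl]-1',4',7',8',9',9a'-hexahydrospiro[cyclopentane-1,6'-quinolizine]-3'-carboxylate | C[C@@H](/C=C\[C@@H](O)/C=C(/Cl)CCO[Si](C)(C)C(C)(C)C)[C@H]1CCC[C@]12CCC[C@@H]3CC=C(C(=O)OC)CN23 | intermediate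
32 | methyl (1S,2R,9a'R)-2-[(2S,3Z,5R,6E)-7-chloro-5,9-dihydroxynona-3,6-dien-2-yl]-1',4',7',8',9',9a'-hexahydrospiro[cyclopentane-1,6'-quinolizine]-3'-carboxylate | C[C@@H](/C=C\[C@@H](O)/C=C(/Cl)CCO)[C@H]1CCC[C@]12CCC[C@@H]3CC=C(C(=O)OC)CN23 | intermediate
33 | (1S,2R,9a'R)-2-[(2S,3Z,5R,6E)-7-chloro-5,9-dihydroxynona-3,6-dien-2-yl]-1',4',7',8',9',9a'-hexahydrospiro[cyclopentane-1,6'-quinolizine]-3'-carboxylic acid | C[C@@H](/C=C\[C@@H](O)/C=C(/Cl)CCO)[C@H]1CCC[C@]12CCC[C@@H]3CC=C(C(=O)O)CN23 | intermediate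
34 | target macrolactone CNP0129639.4 (5R,9S,13R,14S,17R; 15Z; 18E) | C[C@H]1/C=C\[C@@H](O)/C=C(/Cl)CCOC(=O)C2=CC[C@H]3CCC[C@]4(CCC[C@H]14)N3C2 | target

**Step count and risks**

Total step count: 26. Longest linear sequence: 22 steps (steps 1–17, then 22–26); the side-chain aldehyde 29 takes 4 steps (18–21).

Steps most likely to fail:

1. Step 5 (acylnitroso ene). What may go wrong: bonding of the nitroso nitrogen to the less substituted alkene carbon with hydrogen loss from the chain (bridged lactam), or bimolecular decay of the acylnitroso species before cyclisation. Fallback, setting out from 7 and returning at 11: the N–C9 bond is made by a polar halocyclisation in which ring size and Markovnikov bias point the same way. Ester 7 is treated with O-benzylhydroxylamine hydrochloride and LiN(SiMe3)2 in THF to give the O-benzyl hydroxamate F1. Br2 and K2CO3 in aqueous MeCN should then give the bromo lactam F2 by 5-exo attack of nitrogen on the bromonium ion at the fully substituted carbon, with the ring fusion again forced cis. Hydrogenation over Raney Ni with Et3N removes bromine, the benzyl group and the N–O bond and delivers 11.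

2. Step 26 (macrolactonisation of the unprotected dihydroxy acid). What may go wrong: competing acylation at the secondary C17 hydroxyl or oligomerisation during ring closure. Fallback, setting out from 31 and returning at 34: the C17 hydroxyl is silylated with TBDPSCl and imidazole to give the bis-silyl ether F3. The primary TBS ether is cleaved selectively with HF·pyridine buffered with pyridine to give the primary alcohol F4. Saponification with LiOH gives the seco acid F5, MNBA/DMAP lactonisation gives the silylated macrolactone F6, and HF·pyridine removes the TBDPS group to give 34.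

3. Step 22 (asymmetric alkynylation). What may go wrong: poor facial selectivity with this β-chloro enal, or methyl transfer from zinc in place of alkynyl transfer. Fallback, setting out from 24 and 29 and returning at 30: the stereocentre is set by reduction instead of addition. Alkyne 24 is deprotonated with LiN(SiMe3)2 in THF at −78 °C and added to 29 to give the carbinol as a mixture of C17 epimers F7. MnO2 oxidation gives the ynone F8. Noyori transfer hydrogenation with RuCl(p-cymene)[(S,S)-TsDPEN] in HCO2H/Et3N, the alkynyl group taking the role of the aryl group in the usual model, should return 30.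

**Further compounds**

F1 | step 5 | N-(benzyloxy)-2-[(1R)-2-(4,4-diethoxybutyl)cyclopent-2-en-1-yl]acetamide | O=C(C[C@@H]1C(CCCC(OCC)OCC)=CCC1)NOCc1ccccc1
F2 | step 5 | (3aR,6S,6aS)-1-(benzyloxy)-6-bromo-6a-(4,4-diethoxybutyl)hexahydrocyclopenta[b]pyrrol-2(1H)-one | O=C1C[C@H]2CC[C@H](Br)[C@@]2(CCCC(OCC)OCC)N1OCc1ccccc1
F3 | step 26 | methyl ester 31 with C17–O-tert-butyldiphenylsilyl (C21–OTBS retained) | C[C@@H](/C=C\[C@@H](O[Si](c5ccccc5)(c6ccccc6)C(C)(C)C)/C=C(/Cl)CCO[Si](C)(C)C(C)(C)C)[C@H]1CCC[C@]12CCC[C@@H]3CC=C(C(=O)OC)CN23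
F4 | step 26 | C17–O-TBDPS methyl ester with free C21–OH | C[C@@H](/C=C\[C@@H](O[Si](c5ccccc5)(c6ccccc6)C(C)(C)C)/C=C(/Cl)CCO)[C@H]1CCC[C@]12CCC[C@@H]3CC=C(C(=O)OC)CN23
F5 | step 26 | C17–O-TBDPS seco acid | C[C@@H](/C=C\[C@@H](O[Si](c5ccccc5)(c6ccccc6)C(C)(C)C)/C=C(/Cl)CCO)[C@H]1CCC[C@]12CCC[C@@H]3CC=C(C(=O)O)CN23
F6 | step 26 | C17–O-TBDPS ether of macrolactone 34 | C[C@H]1/C=C\[C@@H](O[Si](c5ccccc5)(c6ccccc6)C(C)(C)C)/C=C(/Cl)CCOC(=O)C2=CC[C@H]3CCC[C@]4(CCC[C@H]14)N3C2
F7 | step 22 | propargylic alcohol 30 as a mixture of C17 epimers | C[C@@H](C#CC(O)/C=C(/Cl)CCO[Si](C)(C)C(C)(C)C)[C@H]1CCC[C@]12CCC[C@@H]3CC=C(C(=O)OC)CN23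
F8 | step 22 | C17 ynone corresponding to 30 | C[C@@H](C#CC(=O)/C=C(/Cl)CCO[Si](C)(C)C(C)(C)C)[C@H]1CCC[C@]12CCC[C@@H]3CC=C(C(=O)OC)CN23
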